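## Structural features

The target joins three units: a 2-methoxy-3,5-dimethyl-4-pyranone, a six-membered carbocycle, and an (E)-trisubstituted alkenyl chain that ends in an ethyl ketone. Atoms are labelled as follows:
- chain: C1–C6 from the ethyl end (C3 ketone, C4 methine with methyl, C5=C6 alkene with methyl on C6);
- carbocycle: C7–C12 (C7 carries the chain, C8–C9 is the epoxide with methyl on C8, C10=C11 is the alkene with methyl on C10, C12 is quaternary with a methyl group);
- pyranone: O1', C2'–C6' (C2' on C12, methyl groups on C3' and C5', C4' carbonyl, C6' methoxy carbon).

Four contiguous stereocentres (C12, C7, C8, C9) sit on the carbocycle: the pyranone on C12 and the chain on C7 are cis, and the epoxide oxygen lies on the opposite face. The fifth centre, C4, is separated from C7 by the C5=C6 alkene. The fragile groups are C4 (both α to the ketone and allylic, so it can epimerise or slip into conjugation), the vinyl epoxide (acid, halide, low-valent metals), the methoxypyranone (nucleophiles, Lewis-acid demethylation) and, in the intermediates, the 1,3-diene that precedes the epoxide. The real difficulty is the fully substituted pyranone on the quaternary carbon C12: any route that uses the C12 carbonyl as an acyl donor asks a carbon nucleophile to attack a neopentyl carbonyl. The key step turns this around. Because C12 has no hydrogen, a ketone C12–C2'(=O)–C3'H2–CH3 can enolise on one side only, its enol carbon C3' already carries the C3' methyl group, and C4', C5' (with methyl) and C6' form a symmetric 1,3-diacyl unit, so the enol can take up a methylmalonyl unit first at C3' and then at O1'.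

## Logic of the disconnections

**23 ⇒ 21 + 22.** The C4–C5 bond is cut. C4 is the one centre that base can destroy, so it is made last, under non-basic radical-type nickel catalysis, from a racemic partner. The gain is the removal of the whole ketone chain, leaving an sp2 C–I handle and a five-carbon commodity. The forward step must control C4 by the catalyst, keep the (E) geometry and tolerate the epoxide and the pyranone.

**21 ⇒ 20.** The C8–O and C9–O bonds are cut. With iodine on C5 the side-chain alkene is electron-poor, so only the ring diene can compete for an electrophilic oxidant. Two stereocentres disappear and the carbocycle becomes a flat 1,3-diene. The forward step must choose C8=C9 over C10=C11 and the face anti to the C7 substituent, without acid.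

**20 ⇒ 19.** The O–CH3 bond is cut. A 2-methoxy-4-pyranone is the O-methyl isomer of a 4-hydroxy-2-pyranone, which is what carbonyl condensation delivers. The forward step must methylate the lactone carbonyl oxygen and not O4, which calls for a hard electrophile and no base.

**19 ⇒ 17.** The C6–CH3 and C5–I bonds are cut (retro-carbometalation). A terminal alkyne is the smallest precursor of the (E)-alkenyl iodide, and syn addition fixes the geometry. The forward step must place methyl on the internal carbon next to the crowded C7 and must tolerate the acidic pyranone, which it does as the aluminium salt.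

**17 ⇒ 16 + 15 (key disconnection).** The C3'–C4' and O1'–C6' bonds are cut. The heterocycle falls apart into the enol of a C12 ethyl ketone and a symmetric three-carbon diacyl unit, so the hindered carbonyl is only ever a nucleophile. One ring and both remaining methyl-bearing carbons are removed. The forward step needs C-acylation before O-acylation and an acid scavenger that spares the diene.

**16 ⇒ 13 and 15 ⇒ 14.** The O–Si bond and the two C–Cl bonds are cut. These are activations only. The demand is an enolisation method that leaves the alkyne C–H and the allylic, propargylic C7–H alone.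

**13 ⇒ 12.** The C5–C6 bond is cut (one-carbon homologation of an aldehyde). The alkyne carbon C6 is thus traced to a formyl group on C7. The forward step must act on the aldehyde and not on the hindered ketone, and must not epimerise C7.

**12 ⇒ 10.** The C2'–C3' bond is cut and the two carbonyl groups are folded into a lactone acetal. This differentiates them (acid level on C12, aldehyde level on C7, the latter masked) and ties C7 and C12 into a cis-fused ring. The forward step must stop after one ethyl addition.

**10 ⇒ 4 + 8.** The C7–C8 and C11–C12 bonds are cut, with CO2 re-inserted between C8 and C11. The carbocycle, the quaternary centre and the cis C7/C12 relationship come from one cycloaddition, and the diene is left behind by the loss of CO2. The forward step needs the right orientation (methyl-bearing diene terminus to C7) and attack anti to the acetal substituent.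

**8 ⇒ 6 + 7, and 6 ⇒ 5.** The acetal C–O bond is cut, then the hydroxybutenolide is traced to a furoic acid by oxidative decarboxylation. The auxiliary is cheap and the acetal carbon is the only source of absolute configuration. The demand is access to one acetal epimer.

**4 ⇒ 3 ⇒ 1 + 2.** The lactone C–O bond and the C–C bond between the ester α-carbon and the carbinol carbon are cut. The pyranone becomes an ester enolate plus a β-alkoxy enal. The demand is an acid-mediated transposition and ring closure that tolerates E/Z equilibration.

## Other disconnections considered

**Alternative 1:** The cut is at C7–C12 and C8–C9, with the pyranone lactone kept as a C12–C2'(=O)–O–C9 bridge.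
- Forward key step: the pyranone A3 (the same diene as 4, but mapped with its C3 as C12 and its C6 as C9) takes up the (Z)-alkenylborane A2 in a [4+2] reaction mild enough for the bridged lactone to survive. Oxidative work-up turns C8–B into C8–OH and gives the hydroxy lactone A1.
- In its favour: four ring centres and the C8 oxygen arise in one operation. The C8–O bond comes from a C–B bond with retention, so no late diene epoxidation with its regio- and face-selectivity questions is needed; on this point A1 is better than the chosen plan. C2' already sits on C12 as a carboxyl carbon, which is equal to the chosen plan.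
- Against it: the C9 oxygen is on the lactone face, cis to C2', while the target needs it trans. The lactone must therefore be opened, the allylic C9 hydroxyl activated and displaced by the C8 alkoxide, and an allylic secondary sulfonate can ionise instead of inverting. The epoxide then exists before the pyranone and the side chain, and would have to survive an alkyllithium, an acid chloride with HCl, and carboalumination. The opened lactone leaves a neopentyl carboxyl on C12, so the pyranone problem is postponed, not solved. Face selectivity rests on the acyclic dioxolane centre of A2, and the orientation of an alkenylborane toward an unsymmetrical pyranone is harder to predict.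
- Comparison: stronger on the oxygenation pattern, one pericyclic step against cycloaddition plus epoxidation, but weaker in step economy (inversion sequence, unmasking of the dioxolane) and in the order of events it forces on the vinyl epoxide.

**Alternative 2:** The cut is at C6–C7 and C12–CH3; the carbocycle comes from an arene.
- Forward key step: the alkenyllithium A6 adds to an ortho carbon of the chromium tricarbonyl complex A5 on the face away from the metal. Methylation at chromium and migration to the ipso carbon from the metal face, followed by decomplexation, gives the diene A4.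
- In its favour: it is highly convergent. The complete chain, its (E) alkene and the C4 centre (held at the alcohol oxidation level, so not epimerisable) arrive in one step; on side-chain construction A4 is better than the chosen plan, which needs a late coupling of a new type. C7 and C12 are set together, trans addition gives the required cis relation of chain and C12 carbon substituent, and the diene C8=C9–C10=C11 is formed directly. Ring stereocontrol by an auxiliary is equal in both plans.
- Against it: stoichiometric chromium. Simple alkyl electrophiles tend to be delivered with carbonyl insertion, so an acetyl group in place of the methyl group on C12 is a real danger. The oxazoline on quaternary C12 must be converted into the ethyl ketone (or another pyranone precursor) over several steps at a neopentyl centre. Epoxidation must later distinguish the ring diene from an electron-rich side-chain alkene, where the chosen plan has a deactivated iodoalkene and is better. A6 needs its own multi-step synthesis.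
- Comparison: better convergence and control of C4; a more delicate organometallic key step; about equal in total steps once the oxazoline conversion and the fragment synthesis are counted.

**Alternative 3:** The cut is at C7–C8 and C11–C12, with extrusion of CO2.
- Forward key step: the pyranone A3 and the alkoxybutenolide A8 combine in a [4+2] reaction, and the bridged adduct loses CO2 to give the cis-fused diene A7.
- In its favour: the ring, the quaternary centre, the C7/C12 relationship and the diene come from one operation, with absolute control from a ring acetal. A7 is identical with 10, A3 with 4 and A8 with 8, so this is the construction used in step 5; on ring construction the alternative is the exact equal of the chosen plan. As a single step it forms more of the skeleton (one ring, two C–C bonds, two stereocentres) than the pyranone annulation and is the better step on that count.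
- Against it as the strategy-bearing step: it solves the carbocycle but not the heterocycle. A plan centred on it still needs a way to hang a fully substituted pyranone on C12, and the usual one (a keto ester dianion acylated by a C12 acyl donor) fails at the neopentyl carbonyl. Its orientation relies on sterics against the directing effect of the two pyranone methyl groups, and it needs high temperature.
- Comparison: the two disconnections are complementary. The chosen one gives the lactone carbonyl of A7 its purpose (ethyl ketone, then enol, then double acylation). Mechanistically it is a pericyclic step with an orientation risk against a polar acylation with a hindrance risk. Step economy is identical because both belong to the same route.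

Key step: step 10

Assumption: the auxiliary is (+)-menthol, whose (5S) acetal in 8 shields the butenolide face that must stay free; the enol ether geometry of 16 and the hemiketal configuration of 11 are of no consequence.

## Route

Step 1
Reactants: 1 ethyl propanoate; 2 (2E)-3-ethoxy-2-methylprop-2-enal
Product: 3 ethyl (4E)-5-ethoxy-3-hydroxy-2,4-dimethylpent-4-enoate (diastereomer mixture)
Conditions: LiN(iPr)2, THF, −78 °C; then 2, −78 °C; AcOH
Reagents that add atoms: none
Why: Aldol addition of the lithium ester enolate to the aldehyde of the vinylogous formate occurs 1,2 at low temperature; both new stereocentres are erased in step 2, so no control is needed.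

Step 2
Reactants: 3 ethyl (4E)-5-ethoxy-3-hydroxy-2,4-dimethylpent-4-enoate
Product: 4 3,5-dimethyl-2H-pyran-2-one
Conditions: TsOH·H2O (10 mol %), PhMe, 110 °C, ethanol distilled off
Reagents that add atoms: none
Why: Acid ionises the allylic alcohol with help from the enol ether (allylic transposition to the 5-oxopent-3-enoate), E/Z equilibration through the dienol lets the enol oxygen reach the ester, and enol lactonisation is driven by loss of ethanol and the stability of the 2-pyranone.

Step 3
Reactants: 5 3-methylfuran-2-carboxylic acid
Product: 6 5-hydroxy-3-methylfuran-2(5H)-one (racemic)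
Conditions: O2, hν (visible), methylene blue (cat.), MeOH, 0 °C
Reagents that add atoms: dioxygen, O=O
Why: Sensitised [4+2] addition of singlet oxygen across C2/C5 of the furan and decarboxylative fragmentation of the endoperoxide is the established photooxygenation of 2-furoic acids to 5-hydroxybutenolides.

Step 4
Reactants: 6 5-hydroxy-3-methylfuran-2(5H)-one; 7 (1S,2R,5S)-(+)-menthol
Product: 8 (5S)-3-methyl-5-{[(1S,2R,5S)-5-methyl-2-(propan-2-yl)cyclohexyl]oxy}furan-2(5H)-one
Conditions: camphorsulfonic acid (cat.), PhMe, reflux (Dean–Stark); crystallisation, mother liquor re-equilibrated with acid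
Reagents that add atoms: none
Why: Acid-catalysed acetalisation of the pseudo-acid; the two C5 epimers interconvert through the oxocarbenium ion, so the (5S) epimer should be collected by crystallisation (or chromatography) and the other recycled, which sets the acetal centre that later relays all absolute configuration.

Step 5
Reactants: 4 3,5-dimethyl-2H-pyran-2-one; 8 (5S)-3-methyl-5-(menthyloxy)furan-2(5H)-one
Product: 10 (3S,3aS,7aR)-4,6,7a-trimethyl-3-{[(1S,2R,5S)-5-methyl-2-(propan-2-yl)cyclohexyl]oxy}-3a,7a-dihydro-2-benzofuran-1(3H)-one, via bridged lactone adduct 9 (not isolated)
Conditions: 4 (3 equiv), BHT (cat.), PhMe, 140 °C, sealed tube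
Reagents that add atoms: none
Why: Diels–Alder reaction followed by retro-Diels–Alder loss of CO2; the diene should add to the face of 8 anti to the menthyloxy group and join its methyl-bearing carbon to the unsubstituted butenolide carbon (the other orientation would bond two fully substituted carbons), so C7 and the quaternary C12 are set cis by the acetal centre and the endo/exo outcome is erased with the CO2.

Step 6
Reactants: 10 cis-fused menthyloxy lactone diene
Product: 12 (1S,6R)-2,4,6-trimethyl-6-propanoylcyclohexa-2,4-diene-1-carbaldehyde, via lactol 11 (not isolated)
Conditions: EtLi (1.05 equiv), THF, −78 °C; AcOH, −78 °C → rt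
Reagents that add atoms: ethyllithium, [Li]CC
Why: 1,2-Addition of one equivalent of an organolithium to a lactone that cannot enolise (C12 is quaternary); the tetrahedral alkoxide is held at −78 °C until the acidic quench, after which ring–chain tautomerism of the lactol releases the hindered ketone and a hemiacetal that loses menthol to give the aldehyde.

Step 7
Reactants: 12 (1S,6R)-2,4,6-trimethyl-6-propanoylcyclohexa-2,4-diene-1-carbaldehyde
Product: 13 1-[(1R,6S)-6-ethynyl-1,3,5-trimethylcyclohexa-2,4-dien-1-yl]propan-1-one
Conditions: TMSCHN2, n-BuLi, THF, −78 °C; then 12, −78 → 0 °C; AcOH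
Reagents that add atoms: trimethylsilyldiazomethane, C[Si](C)(C)C=[N+]=[N-]
Why: Colvin rearrangement: the lithiated diazomethane adds to the aldehyde faster than to the neopentyl-type ketone, Peterson elimination gives the diazoalkene and the alkylidene carbene rearranges by 1,2-hydrogen shift; low temperature and the absence of alkoxide in methanol protect the allylic, α-formyl C7 centre.

Step 8
Reactants: 14 methylmalonic acid
Product: 15 methylmalonyl dichloride
Conditions: SOCl2 (neat), 60 °C; distillation
Reagents that add atoms: thionyl chloride, O=S(Cl)Cl
Why: Standard conversion of a malonic acid into its dichloride; moderate temperature limits decarboxylation and ketene formation.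

Step 9
Reactants: 13 1-[(1R,6S)-6-ethynyl-1,3,5-trimethylcyclohexa-2,4-dien-1-yl]propan-1-one
Product: 16 {[(1Z)-1-[(1R,6S)-6-ethynyl-1,3,5-trimethylcyclohexa-2,4-dien-1-yl]prop-1-en-1-yl]oxy}(trimethyl)silane
Conditions: TMSOTf, Et3N, CH2Cl2, 0 °C; pentane, cold aq. NaHCO3 wash
Reagents that add atoms: trimethylsilyl trifluoromethanesulfonate, C[Si](C)(C)OS(=O)(=O)C(F)(F)F
Why: Soft enolisation to the silyl enol ether; the ketone can enolise only toward C3' because C12 is quaternary, and the amine/silyl triflate pair leaves the alkyne C–H and the allylic, propargylic C7–H untouched, which a lithium amide would not guarantee.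

Step 10
Reactants: 16 trimethylsilyl enol ether of the C12 ethyl ketone; 15 methylmalonyl dichloride
Product: 17 6-[(1R,6S)-6-ethynyl-1,3,5-trimethylcyclohexa-2,4-dien-1-yl]-4-hydroxy-3,5-dimethyl-2H-pyran-2-one
Conditions: 15 (1.2 equiv), 2,6-di-tert-butyl-4-methylpyridine (1.5 equiv), CH2Cl2, −78 °C → rt
Reagents that add atoms: none
Why: The enol ether carbon C3' attacks one acyl chloride of 15 (or the chlorocarbonyl ketene derived from it) and loses Me3SiCl, which forms C3'–C4' and gives a β-diketone acid chloride. This diketone can enolise only toward C2', and the enol oxygen then attacks the second acyl chloride, which forms O1'–C6'; tautomerisation of C4'/C5' gives the aromatic hydroxypyranone. The closest known reaction type is the condensation of ketone silyl enol ethers with malonyl dichlorides to 6-substituted 4-hydroxy-2-pyranones, of which this is a hindered case because C2' sits on a quaternary carbon. The ring closes by 6-exo-trig O-acylation (lactonisation) at C6'. No stereocentre is formed, and C7 and C12 are not touched because neither can enolise. The step needs regiocontrol and C- before O-acylation: the first is secured by the single enolisable side of the ketone and the symmetry of the diacyl unit, the second by the neutral silyl enol ether, which reacts at carbon. The hindered carbonyl acts only as the enol nucleophile and never as an electrophile, which is what avoids acylating a carbon nucleophile with a neopentyl acyl donor. The hindered pyridine takes up the HCl of the lactonisation so that the 1,3-diene and unreacted enol ether are not protonated.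

Step 11
Reactants: 17 alkynyl 4-hydroxy-2-pyranone
Product: 19 4-hydroxy-6-[(1R,6S)-6-[(1E)-1-iodoprop-1-en-2-yl]-1,3,5-trimethylcyclohexa-2,4-dien-1-yl]-3,5-dimethyl-2H-pyran-2-one, via alkenylalane 18 (not isolated)
Conditions: AlMe3 (4 equiv), Cp2ZrCl2 (0.5 equiv), CH2Cl2, 0 °C → rt; then I2, THF, −30 → 0 °C; aq. Na2S2O3, 1 M HCl
Reagents that add atoms: trimethylaluminium, C[Al](C)C; iodine, [I][I]
Why: Negishi zirconium-catalysed methylalumination (syn addition, methyl to the internal carbon C6) and iodinolysis with retention should give the (E)-alkenyl iodide; the first equivalent of AlMe3 turns the acidic pyranone into an aluminium pyranolate that is inert to the reagent, which is why this step precedes O-methylation (a Lewis-acid-bound methoxypyranone could be demethylated).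

Step 12
Reactants: 19 (E)-iodoalkenyl 4-hydroxy-2-pyranone
Product: 20 2-[(1R,6S)-6-[(1E)-1-iodoprop-1-en-2-yl]-1,3,5-trimethylcyclohexa-2,4-dien-1-yl]-6-methoxy-3,5-dimethyl-4H-pyran-4-one
Conditions: MeOTf (1.3 equiv), CH2Cl2, 0 °C → rt; aq. NaHCO3
Reagents that add atoms: methyl trifluoromethanesulfonate, COS(=O)(=O)C(F)(F)F
Why: A hard methylating agent without base alkylates the neutral 4-hydroxy-2-pyranone at its most basic site, the lactone carbonyl oxygen, and loss of the 4-OH proton from the pyrylium ion gives the 2-methoxy-4-pyranone; the acid set free is buffered by the basic pyranone until the bicarbonate wash, which spares the diene.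

Step 13
Reactants: 20 (E)-iodoalkenyl methoxypyranone diene
Product: 21 2-[(1R,4R,5S,6S)-5-[(1E)-1-iodoprop-1-en-2-yl]-2,4,6-trimethyl-7-oxabicyclo[4.1.0]hept-2-en-4-yl]-6-methoxy-3,5-dimethyl-4H-pyran-4-one
Conditions: dimethyldioxirane (1.05 equiv), acetone, −20 °C
Reagents that add atoms: dimethyldioxirane, CC1(C)OO1
Why: Electrophilic epoxidation under neutral conditions: the iodoalkene and the pyranone are electron-poor, C10=C11 is shielded on both faces by the two C12 substituents, and the C7 side chain covers one face of C8=C9, so oxygen should enter C8=C9 anti to the side chain and set C8 and C9 by substrate control.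

Step 14
Reactants: 21 epoxy (E)-alkenyl iodide; 22 2-bromopentan-3-one (racemic)
Product: 23 2-methoxy-3,5-dimethyl-6-[(1R,4R,5R,6S)-2,4,6-trimethyl-5-[(2E,4R)-4-methyl-5-oxohept-2-en-2-yl]-7-oxabicyclo[4.1.0]hept-2-en-4-yl]-4H-pyran-4-one
Conditions: NiBr2·diglyme (10 mol %), chiral bis(oxazoline) ligand (12 mol %, antipode chosen for 4R), Mn powder (3 equiv), 22 (1.5 equiv), DMA, 0 °C
Reagents that add atoms: none
Why: Proposed new method: zerovalent nickel inserts into the C5–I bond, 22 is converted by halogen abstraction at monovalent nickel into a planar α-keto radical (both enantiomers converge), the radical is captured by the alkenylnickel species and reductive elimination from trivalent nickel inside the chiral ligand sphere forms C4–C5 with retention of the (E) geometry and sets C4 by catalyst control, with Mn as terminal reductant; the closest known reaction types are the nickel/bis(oxazoline) stereoconvergent coupling of racemic α-bromo ketones with alkenylzirconium reagents and the asymmetric nickel-catalysed reductive coupling of alkenyl bromides with secondary alkyl chlorides, and the non-basic conditions are what the epimerisable, deconjugated C4 centre requires.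

## Compound list

1 | ethyl propanoate | CCC(=O)OCC | starting material
2 | (2E)-3-ethoxy-2-methylprop-2-enal | CCO/C=C(\C)C=O | starting material
3 | ethyl (4E)-5-ethoxy-3-hydroxy-2,4-dimethylpent-4-enoate (mixture of C2/C3 diastereomers) | CCO/C=C(\C)C(O)C(C)C(=O)OCC | intermediate
4 | 3,5-dimethyl-2H-pyran-2-one | O=C1OC=C(C)C=C1C | intermediate
5 | 3-methylfuran-2-carboxylic acid | Cc1ccoc1C(=O)O | starting material
6 | 5-hydroxy-3-methylfuran-2(5H)-one (racemic) | CC1=CC(O)OC1=O | intermediate
7 | (1S,2R,5S)-(+)-menthol | O[C@H]1C[C@@H](C)CC[C@@H]1C(C)C | starting material
8 | (5S)-3-methyl-5-{[(1S,2R,5S)-5-methyl-2-(propan-2-yl)cyclohexyl]oxy}furan-2(5H)-one | O=C1O[C@H](O[C@H]2C[C@@H](C)CC[C@@H]2C(C)C)C=C1C | intermediate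
9 | bridged lactone adduct, formed in the flask and not isolated: 2-oxabicyclo[2.2.2]oct-5-en-3-one fused to the menthyloxy butyrolactone, endo isomer drawn (lactone bridge anti to the butyrolactone ring); the exo isomer gives the same 10 | C[C@]12C=C(C)[C@H](OC1=O)[C@@]1(C)C(=O)O[C@H](O[C@H]3C[C@@H](C)CC[C@@H]3C(C)C)[C@@H]21 | intermediate
10 | (3S,3aS,7aR)-4,6,7a-trimethyl-3-{[(1S,2R,5S)-5-methyl-2-(propan-2-yl)cyclohexyl]oxy}-3a,7a-dihydro-2-benzofuran-1(3H)-one (cis ring fusion, menthyloxy group anti to the carbocycle) | O=C1O[C@H](O[C@H]3C[C@@H](C)CC[C@@H]3C(C)C)[C@H]2C(C)=CC(C)=C[C@@]12C | intermediate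
11 | (3S,3aS,7aR)-1-ethyl-4,6,7a-trimethyl-3-(menthyloxy)-1,3,3a,7a-tetrahydro-2-benzofuran-1-ol, formed in the flask and not isolated (either configuration at C1; lithium alkoxide before the quench) | CCC1(O)O[C@H](O[C@H]3C[C@@H](C)CC[C@@H]3C(C)C)[C@H]2C(C)=CC(C)=C[C@@]12C | intermediate
12 | (1S,6R)-2,4,6-trimethyl-6-propanoylcyclohexa-2,4-diene-1-carbaldehyde (formyl and propanoyl groups cis) | O=C[C@H]1C(C)=CC(C)=C[C@@]1(C)C(=O)CC | intermediate
13 | 1-[(1R,6S)-6-ethynyl-1,3,5-trimethylcyclohexa-2,4-dien-1-yl]propan-1-one (ethynyl and propanoyl groups cis) | C#C[C@H]1C(C)=CC(C)=C[C@@]1(C)C(=O)CC | intermediate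
14 | methylmalonic acid (2-methylpropanedioic acid) | CC(C(=O)O)C(=O)O | starting material
15 | methylmalonyl dichloride (2-methylpropanedioyl dichloride) | CC(C(=O)Cl)C(=O)Cl | intermediate
16 | {[(1Z)-1-[(1R,6S)-6-ethynyl-1,3,5-trimethylcyclohexa-2,4-dien-1-yl]prop-1-en-1-yl]oxy}(trimethyl)silane | C#C[C@H]1C(C)=CC(C)=C[C@@]1(C)/C(O[Si](C)(C)C)=C/C | intermediate
17 | 6-[(1R,6S)-6-ethynyl-1,3,5-trimethylcyclohexa-2,4-dien-1-yl]-4-hydroxy-3,5-dimethyl-2H-pyran-2-one | C#C[C@H]1C(C)=CC(C)=C[C@@]1(C)c1oc(=O)c(C)c(O)c1C | intermediate
18 | (E)-alkenyl(dimethyl)alane from 17, pyranone oxygen bound as O–AlMe2, formed in the flask and not isolated | C[Al](C)/C=C(\C)[C@H]1C(C)=CC(C)=C[C@@]1(C)c1oc(=O)c(C)c(O[Al](C)C)c1C | intermediate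
19 | 4-hydroxy-6-[(1R,6S)-6-[(1E)-1-iodoprop-1-en-2-yl]-1,3,5-trimethylcyclohexa-2,4-dien-1-yl]-3,5-dimethyl-2H-pyran-2-one | I/C=C(\C)[C@H]1C(C)=CC(C)=C[C@@]1(C)c1oc(=O)c(C)c(O)c1C | intermediate
20 | 2-[(1R,6S)-6-[(1E)-1-iodoprop-1-en-2-yl]-1,3,5-trimethylcyclohexa-2,4-dien-1-yl]-6-methoxy-3,5-dimethyl-4H-pyran-4-one | I/C=C(\C)[C@H]1C(C)=CC(C)=C[C@@]1(C)c1oc(OC)c(C)c(=O)c1C | intermediate
21 | 2-[(1R,4R,5S,6S)-5-[(1E)-1-iodoprop-1-en-2-yl]-2,4,6-trimethyl-7-oxabicyclo[4.1.0]hept-2-en-4-yl]-6-methoxy-3,5-dimethyl-4H-pyran-4-one (epoxide anti to the iodoalkenyl and pyranone groups) | I/C=C(\C)[C@H]1[C@]2(C)O[C@@H]2C(C)=C[C@@]1(C)c1oc(OC)c(C)c(=O)c1C | intermediate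
22 | 2-bromopentan-3-one (racemic) | CCC(=O)C(C)Br | starting material
23 | 2-methoxy-3,5-dimethyl-6-[(1R,4R,5R,6S)-2,4,6-trimethyl-5-[(2E,4R)-4-methyl-5-oxohept-2-en-2-yl]-7-oxabicyclo[4.1.0]hept-2-en-4-yl]-4H-pyran-4-one | CCC(=O)[C@H](C)/C=C(\C)[C@H]1[C@]2(C)O[C@@H]2C(C)=C[C@@]1(C)c1oc(OC)c(C)c(=O)c1C | target

## Step count and least certain steps

Total step count: 14. Longest linear sequence: 11 steps (5 → 6 → 8 → 10 → 12 → 13 → 16 → 17 → 19 → 20 → 21 → 23; the branch from 1 has the same length).

**Step 14 (Proposed new method).** Most likely to fail by unproductive consumption of the two electrophiles (homocoupling, reduction of the bromo ketone by the metal reductant) or by weak catalyst control at C4, because this pairing of an alkenyl iodide with an α-bromo dialkyl ketone under reductive conditions has no direct precedent and the alkenyl partner is β,β-disubstituted. Opening of the vinyl epoxide by low-valent nickel or by halide is a second hazard. Fallback with known chemistry, from 21 to 23: 22 is converted with zinc dust in THF into the zinc enolate of pentan-3-one F1 (a Reformatsky reagent), which is coupled with 21 under Pd2(dba)3/P(t-Bu)3 at room temperature (palladium-catalysed alkenylation of a zinc enolate). C4 is then not controlled, so 23 is formed together with its C4 epimer F2; the two are diastereomers and are separated by chromatography.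

**Step 10 (key step).** Most likely to fail by O-acylation or protodesilylation of the enol ether in place of C-acylation at the crowded C3', by self-condensation of the ketene derived from 15, or by acid-induced isomerisation of the diene if the scavenging of HCl is incomplete. Fallback, from 13 to 17: the two bonds are made in separate operations. Soft-enolisation C-acylation of 13 (MgBr2·OEt2, i-Pr2NEt, CH2Cl2) with commercial methyl 3-chloro-2-methyl-3-oxopropanoate gives the diketo ester F3, and DBU in hot toluene closes the ring by lactonisation with loss of methanol to give 17. The C12 carbonyl is still used only as an enolate.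

**Step 5.** Most likely to fail by cycloaddition in the wrong orientation: the two pyranone methyl groups direct the carbonyl-bearing butenolide carbon toward the methyl-bearing diene terminus, and only sterics oppose this. Slow reaction of two hindered partners and thermal 1,5-hydrogen shift or a second cycloaddition of the product diene at 140 °C are further hazards. Fallback, from 8 to 10: a diene with a dominant directing group replaces the pyranone. (E)-2-Methylpent-2-enal is converted (TBSOTf, Et3N) into the silyl dienol ether F4, whose oxygen-bearing terminus must bond to the carbonyl-bearing butenolide carbon. Cycloaddition with 8 (toluene, 110 °C, anti to the menthyloxy group) gives the cyclohexene silyl ether F5. Catalytic TsOH in benzene then causes 1,4-elimination of the silanol through the allyl cation; only C8–H can be lost because C12 is quaternary, so the product is 10.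

**Step 6.** Most likely to fail by collapse of the tetrahedral alkoxide before the quench, with a second addition of ethyllithium to the liberated aldehyde, and by epimerisation or conjugation at C7 of the keto aldehyde in the presence of lithium alkoxides. Fallback, from 10 to 13 (12 is bypassed): the order of the two carbonyl operations is reversed. Aqueous acetic acid hydrolyses the acetal to the hydroxy lactone F6. The Ohira–Bestmann reagent with K2CO3 in methanol converts its open formyl carboxylate form into the alkynyl acid F7. Ethyllithium (3.2 equiv, Et2O, 0 °C) then gives 13 by the carboxylate-to-ketone reaction, which stops at the geminal dialkoxide.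

**Step 13.** Most likely to fail by competing oxidation of C10=C11, attack on the face of the side chain, over-oxidation to a bis-epoxide, or acid-induced opening of the vinyl epoxide during isolation. Fallback, from 20 to 21: the oxygen is delivered across the whole diene and then edited. Sensitised photooxygenation ([4+2] of singlet oxygen on the face anti to the C7 and C12 groups) gives the endoperoxide F8. Triphenylphosphine attacks the oxygen on the secondary carbon C11, and the C8 alkoxide closes onto C9 in a syn displacement with allylic shift, which gives the C8–C9 epoxide on the required face and the C10=C11 alkene of 21.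

## Further compounds

F1 | step 14 | bromo(pent-2-en-3-olato)zinc, the zinc enolate of pentan-3-one | CC=C(CC)O[Zn]Br
F2 | step 14 | C4 epimer of 23, (2E,4S)-configured side chain | CCC(=O)[C@@H](C)/C=C(\C)[C@H]1[C@]2(C)O[C@@H]2C(C)=C[C@@]1(C)c1oc(OC)c(C)c(=O)c1C
F3 | step 10 | methyl 5-[(1R,6S)-6-ethynyl-1,3,5-trimethylcyclohexa-2,4-dien-1-yl]-2,4-dimethyl-3,5-dioxopentanoate (mixture at C2/C4) | C#C[C@H]1C(C)=CC(C)=C[C@@]1(C)C(=O)C(C)C(=O)C(C)C(=O)OC
F4 | step 5 | tert-butyl(dimethyl){[(1E,3E)-2-methylpenta-1,3-dien-1-yl]oxy}silane | C/C=C/C(C)=C/O[Si](C)(C)C(C)(C)C
F5 | step 5 | (3S,3aS,7aS)-7-{[tert-butyl(dimethyl)silyl]oxy}-4,6,7a-trimethyl-3-(menthyloxy)-3a,4,7,7a-tetrahydro-2-benzofuran-1(3H)-one (C4/C7 epimers, both centres lost on elimination) | O=C1O[C@H](O[C@H]3C[C@@H](C)CC[C@@H]3C(C)C)[C@H]2C(C)C=C(C)C(O[Si](C)(C)C(C)(C)C)[C@@]12C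
F6 | step 6 | (3aS,7aR)-3-hydroxy-4,6,7a-trimethyl-3a,7a-dihydro-2-benzofuran-1(3H)-one (either anomer) | O=C1OC(O)[C@H]2C(C)=CC(C)=C[C@@]12C
F7 | step 6 | (1R,6S)-6-ethynyl-1,3,5-trimethylcyclohexa-2,4-diene-1-carboxylic acid | C#C[C@H]1C(C)=CC(C)=C[C@@]1(C)C(=O)O
F8 | step 13 | endoperoxide of 20: peroxide bridge from C8 to C11 on the face anti to the iodoalkenyl and pyranone groups, C9=C10 alkene | I/C=C(\C)[C@H]1[C@@]2(C)C=C(C)[C@H](OO2)[C@@]1(C)c1oc(OC)c(C)c(=O)c1C
A1 | alternative 1 | bridged hydroxy lactone: 7-hydroxy-4,6,7-trimethyl-8-(2,2-dimethyl-1,3-dioxolan-4-yl)-2-oxabicyclo[2.2.2]oct-5-en-3-one, hydroxyl anti to the lactone bridge | O=C1O[C@H]2C(C)=C[C@]1(C)[C@@H]([C@@H]3COC(C)(C)O3)[C@]2(C)O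
A2 | alternative 1 | (Z)-dicyclohexyl{1-[(4R)-2,2-dimethyl-1,3-dioxolan-4-yl]prop-1-en-2-yl}borane | C/C(B(C1CCCCC1)C1CCCCC1)=C\[C@@H]1COC(C)(C)O1
A3 | alternative 1 | 3,5-dimethyl-2H-pyran-2-one (identical with 4) | O=C1OC=C(C)C=C1C
A4 | alternative 2 | trans-5-alkenyl-6-methyl-6-oxazolinylcyclohexa-1,3-diene carrying the silyl-protected C1–C6 chain | CC[C@@H](O[Si](C)(C)C(C)(C)C)[C@H](C)/C=C(\C)[C@H]1C(C)=CC(C)=C[C@@]1(C)C1=N[C@@H](C(C)(C)C)CO1
A5 | alternative 2 | tricarbonyl{η6-(4S)-4-tert-butyl-2-(3,5-dimethylphenyl)-4,5-dihydro-1,3-oxazole}chromium, written as its components | Cc1cc(C)cc(C2=N[C@@H](C(C)(C)C)CO2)c1.[C-]#[O+].[C-]#[O+].[C-]#[O+].[Cr]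
A6 | alternative 2 | (E)-alkenyllithium of the C1–C6 chain with the C3 silyl ether | CC[C@@H](O[Si](C)(C)C(C)(C)C)[C@H](C)/C=C(\C)[Li]
A7 | alternative 3 | cis-fused menthyloxy lactone of the 3,5-dimethylcyclohexa-2,4-diene (identical with 10) | O=C1O[C@H](O[C@H]3C[C@@H](C)CC[C@@H]3C(C)C)[C@H]2C(C)=CC(C)=C[C@@]12C
A8 | alternative 3 | (5S)-5-(menthyloxy)-3-methylfuran-2(5H)-one (identical with 8) | O=C1O[C@H](O[C@H]2C[C@@H](C)CC[C@@H]2C(C)C)C=C1C
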